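**Retrosynthetic overview**

1. Numbering: ring A is C1–C2–C3–C4–C9, ring B is C4–C5–C6–C7–C8–C9, ring C is C5–C10–C11–C12–C13–C14–C6; C15 sits on C12, C16 on C6, C17 on C9, and the lactone is C2–O–C19(=O)–C18(=C20H2)–C3. The strategy rests on the seven-membered ring C being fused to ring B through C5–C6, with the methyl-bearing quaternary C6 flanked by an oxygen-bearing C13.
2. Last step: the lactone and both epoxides come from a C2=C3/C12=C13 diene acid; the β-epoxide on C2–C3 is opened at C2 by the C19 acid. C18–C20 arrive by Stille coupling on the C2=C3 enol triflate of a C3 ketone.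
3. The C12(CH3)=C13 alkene comes from the C13 ketone (methylenation, conjugate reduction with triflation, reduction); C5–H comes from hydrogen-atom-transfer hydrogenation of C5=C10.
4. Key disconnection: C5–C6 and C10–C11 by a rhodium (5+2) cycloaddition of a ring A enyne (C4 ethynyl, 1-ethoxy vinylcyclopropane on the C9 side chain); rings B and C form together.
5. Ring A: C9 by organocatalytic Michael addition; C4 is tied cis to C17 through a γ-lactone made by palladium carbonylation and later unmasked as the alkyne; the vinylcyclopropane is built from a side-chain alkyne. Ring order: A (from the starting material), then B and C together (step 13), then the lactone (step 27).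

Key step: step 13

Remark 1: α is the face of the ring system that carries C17; β is the opposite face (that of C16 and of the C3 hydroxyl).
Remark 2 (assumption): the cupreine-derived catalyst of step 1 is taken to give the (S)-adduct 3; if the sense of induction is the opposite, its quinidine-derived pseudoenantiomer is used.
Remark 3: the C3 configuration of 15–29 is removed by oxidation in step 20; the β-epimer expected from reversible exo addition is drawn, and the α-epimer would serve equally.

**Route**

Step 1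
Reactants: 1 tert-butyl 2-oxocyclopentane-1-carboxylate; 2 acrolein
Product: 3 tert-butyl (S)-2-oxo-1-(3-oxopropyl)cyclopentane-1-carboxylate
Conditions: cupreine 9-O-(9-phenanthryl) ether (10 mol%), CH2Cl2, −25 °C
Reagents that add atoms: none
Why: Organocatalytic asymmetric Michael addition of an α-substituted β-keto ester to an enal, in which the bifunctional 6′-hydroxy cinchona catalyst binds enol and acrolein and sets the quaternary C9 by catalyst control.

Step 2
Reactants: 3 keto aldehyde; 4 dimethyl (1-diazo-2-oxopropyl)phosphonate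
Product: 5 tert-butyl (S)-1-(but-3-yn-1-yl)-2-oxocyclopentane-1-carboxylate
Conditions: K2CO3, MeOH, 0 °C → rt
Reagents that add atoms: none
Why: Seyferth–Gilbert homologation in the Ohira–Bestmann form, in which the aldehyde should react far faster than the hindered ketone, and the short cold exposure to methoxide should keep retro-Claisen opening of the β-keto ester low.

Step 3
Reactants: 5 alkynyl keto ester
Product: 7 tert-butyl (S)-1-(but-3-yn-1-yl)-2-(trifluoromethanesulfonyloxy)cyclopent-2-ene-1-carboxylate, via potassium enolate 6 (not isolated)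
Conditions: KN(SiMe3)2, THF, −78 °C; then PhNTf2, −78 → 0 °C
Reagents that add atoms: N-phenylbis(trifluoromethanesulfonimide) O=S(=O)(N(c1ccccc1)S(=O)(=O)C(F)(F)F)C(F)(F)F
Why: Enolate O-sulfonylation, regiospecific because C9 is quaternary and only C3 can be deprotonated; the enol triflate masks the ketone and is the handle for step 8.

Step 4
Reactants: 7 enol triflate
Product: 9 tert-butyl (S)-1-[(E)-4-iodo-3-methylbut-3-en-1-yl]-2-(trifluoromethanesulfonyloxy)cyclopent-2-ene-1-carboxylate, via alkenylalane 8 (not isolated)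
Conditions: AlMe3, Cp2ZrCl2 (20 mol%), CH2Cl2, 0 °C → rt; then I2, THF, −30 °C
Reagents that add atoms: trimethylaluminium C[Al](C)C; iodine II
Why: Negishi zirconium-catalysed carboalumination adds methyl (C16) and aluminium syn across the terminal alkyne, and iodinolysis with retention should give the E vinyl iodide; the hindered tert-butyl ester and the enol triflate should not react with AlMe3 at this temperature.

Step 5
Reactants: 9 vinyl iodide; 10 tributyl(1-ethoxyvinyl)stannane
Product: 11 tert-butyl (S)-1-[(E)-5-ethoxy-3-methylhexa-3,5-dien-1-yl]-2-(trifluoromethanesulfonyloxy)cyclopent-2-ene-1-carboxylate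
Conditions: Pd2(dba)3 (2.5 mol%), AsPh3 (20 mol%), CuI (10 mol%), NMP, rt
Reagents that add atoms: none
Why: Stille coupling with retention of alkene geometry, chemoselective because oxidative addition into the C–I bond is much faster than into the enol triflate at room temperature without chloride.

Step 6
Reactants: 11 2-ethoxydiene
Product: 12 tert-butyl (S)-1-[(E)-4-(1-ethoxycyclopropyl)-3-methylbut-3-en-1-yl]-2-(trifluoromethanesulfonyloxy)cyclopent-2-ene-1-carboxylate
Conditions: Et2Zn (1.5 equiv), CH2I2 (1.5 equiv), CH2Cl2, −20 → 0 °C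
Reagents that add atoms: diiodomethane ICI
Why: Simmons–Smith cyclopropanation in the Furukawa form, in which the electrophilic zinc carbenoid should select the electron-rich 1,1-disubstituted enol ether alkene over the trisubstituted alkene and the electron-poor enol triflate, giving the 1-ethoxy vinylcyclopropane.

Step 7
Reactants: 12 ester
Product: 13 (R)-5-[(E)-4-(1-ethoxycyclopropyl)-3-methylbut-3-en-1-yl]-5-(hydroxymethyl)cyclopent-1-en-1-yl trifluoromethanesulfonate
Conditions: i-Bu2AlH (3.5 equiv), CH2Cl2, −78 → 0 °C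
Reagents that add atoms: none
Why: Hydride reduction of the ester to the C17 alcohol; enol triflates and cyclopropyl ethers are not attacked by i-Bu2AlH under these conditions.

Step 8
Reactants: 13 hydroxy enol triflate
Product: 14 (S)-3a-[(E)-4-(1-ethoxycyclopropyl)-3-methylbut-3-en-1-yl]-3,3a,4,5-tetrahydro-1H-cyclopenta[c]furan-1-one (lactone C5(=O)–O–C17 with C3=C4)
Conditions: Pd(PPh3)4 (10 mol%), CO (1 atm), Et3N, MeCN, 65 °C
Reagents that add atoms: carbon monoxide [C-]#[O+]
Why: Palladium-catalysed carbonylative lactonisation (oxidative addition of the enol triflate to zerovalent palladium, CO insertion, capture of the acylpalladium by the C17 hydroxyl in a five-membered closure), which brings in C5 already tied to C17.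

Step 9
Reactants: 14 alkylidene lactone
Product: 15 cis-fused γ-lactone with C3 β-(4-methoxybenzyloxy) and C4 β-H
Conditions: 4-methoxybenzyl alcohol (3 equiv), KOt-Bu (20 mol%), THF, 0 °C → rt
Reagents that add atoms: 4-methoxybenzyl alcohol COc1ccc(CO)cc1
Why: Alkoxide-catalysed oxa-Michael addition to the strained ring-fusion enoate; protonation at C4 can only give the cis-fused lactone, so C5 is fixed on the α face cis to C17, and the reversible addition should settle on the exo (β) C3 ether.

Step 10
Reactants: 15 lactone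
Product: 16 lactol (C5 hemiacetal, both anomers)
Conditions: i-Bu2AlH (1.1 equiv), CH2Cl2, −78 °C
Reagents that add atoms: none
Why: Partial reduction of a γ-lactone, stopped at the lactol because the aluminium hemiacetal is stable at −78 °C.

Step 11
Reactants: 16 lactol; 4 dimethyl (1-diazo-2-oxopropyl)phosphonate
Product: 17 alkynol: cyclopentane with C4 α-ethynyl, C3 β-OPMB, C9 α-CH2OH and C9 β-[(E)-4-(1-ethoxycyclopropyl)-3-methylbut-3-enyl]
Conditions: K2CO3, MeOH, rt
Reagents that add atoms: none
Why: Ohira–Bestmann alkynylation of the open hydroxy-aldehyde tautomer; the C4 configuration set by the lactone is also the favoured one (trans to the C3 ether), so base-mediated equilibration of the aldehyde should lead to the same epimer.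

Step 12
Reactants: 17 alkynol
Product: 18 enyne precursor (C17 tert-butyldimethylsilyl ether of 17)
Conditions: TBSCl, imidazole, DMF, rt
Reagents that add atoms: tert-butyldimethylsilyl chloride CC(C)(C)[Si](C)(C)Cl
Why: Standard silylation of the primary alcohol, giving a C17 ether that survives every step up to step 25.

Step 13
Reactants: 18 enyne precursor
Product: 19 tricyclic diene (C5=C10; C13=C14 ethyl enol ether; C6 β-methyl; C3 β-OPMB; C17 OTBS)
Conditions: [Rh(CO)2Cl]2 (5 mol%), 1,2-dichloroethane (0.01 M), 80 °C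
Reagents that add atoms: none
Why: Monovalent rhodium binds the alkyne and the alkene of the 1-ethoxy vinylcyclopropane, oxidative coupling with opening of the strained C11–C13 bond gives an eight-membered allyl rhodacycle, and reductive elimination forms C10–C11 and frees the catalyst. The closest known reaction is the rhodium-catalysed intramolecular (5+2) cycloaddition of vinylcyclopropanes with alkynes, for which [Rh(CO)2Cl]2 is the usual catalyst with four-atom tethers and in which a 1-alkoxy group on the cyclopropane speeds the reaction. Ring B (six-membered) closes through the C5–C6 bond across the C4–C9–C8–C7 tether, and ring C (seven-membered) is the cycloadduct ring itself, closed by C10–C11. The only new stereocentre, C6, is controlled by ring A: the trans arrangement of the alkyne (C4, α) and the side chain (C9, β) allows only a chair-like tether in which C14 lies equatorial to span ring C, so the C16 methyl ends axial on the β face, anti to C17. The step needs chemoselectivity for cycloaddition over alkyne oligomerisation and over isomerisation of the vinylcyclopropane to a diene, which high dilution, the intramolecular setting and the donor ethoxy group should secure; the unsubstituted cyclopropane makes its two breakable bonds equivalent, and the ethoxy group leaves the enol ether exactly at C13.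

Step 14
Reactants: 19 enol ether
Product: 20 C13 ketone with C5=C10
Conditions: 0.5 M aq. HCl, THF, 0 °C
Reagents that add atoms: water O
Why: Acid hydrolysis of an enol ether (protonation at C14, loss of ethanol from the hemiketal); C5=C10 is not in conjugation with the new ketone and should stay in place, and the TBS and PMB ethers should survive brief cold dilute acid.

Step 15
Reactants: 20 unsaturated ketone
Product: 21 saturated C13 ketone with C5 α-H (trans B/C fusion)
Conditions: Mn(dpm)3 (10 mol%), PhSiH3, t-BuOOH, i-PrOH, rt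
Reagents that add atoms: none
Why: Hydrogen-atom-transfer hydrogenation: a hydrogen atom adds to C10, and the tertiary C5 radical should take its second hydrogen axially from the α face so that C10 stays equatorial, giving the more stable trans-fused chair with C5–H anti to C16.

Step 16
Reactants: 21 ketone
Product: 25 12-methylene-13-ketone, via lithium enolate 22 (not isolated), via Mannich base 23 (not isolated), via trimethylammonium iodide 24 (not isolated)
Conditions: LiN(i-Pr)2, THF, −78 °C; Me2N=CH2+ I−, −78 °C → rt; then MeI, MeOH, rt; then aq. NaHCO3, CH2Cl2, rt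
Reagents that add atoms: N,N-dimethylmethyleneiminium iodide (Eschenmoser's salt) C=[N+](C)C.[I-]; iodomethane CI (ends in 24 only)
Why: Kinetic enolisation should occur at C12 and not at the neopentyl C14; a Mannich reaction with Eschenmoser's salt, quaternisation and base-induced elimination then install C15 as an exocyclic methylene.

Step 17
Reactants: 25 α-methylene ketone
Product: 27 C12(CH3)=C13 enol triflate, via lithium enolate 26 (not isolated)
Conditions: LiBH(sec-Bu)3, THF, −78 °C; then PhNTf2, −78 → 0 °C
Reagents that add atoms: N-phenylbis(trifluoromethanesulfonimide) O=S(=O)(N(c1ccccc1)S(=O)(=O)C(F)(F)F)C(F)(F)F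
Why: Conjugate hydride addition to the exocyclic enone turns the methylene into the C15 methyl and gives the C12=C13 enolate regiospecifically, which is trapped on oxygen as the tetrasubstituted enol triflate.

Step 18
Reactants: 27 enol triflate
Product: 28 C12=C13 alkene (12-methyl; C3 β-OPMB; C17 OTBS)
Conditions: Pd(OAc)2 (5 mol%), PPh3, HCO2H, n-Bu3N, DMF, 60 °C
Reagents that add atoms: none
Why: Palladium-catalysed formate reduction of an enol triflate (oxidative addition, hydride from formate with loss of CO2, reductive elimination), which places the trisubstituted alkene exactly where the triflate was.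

Step 19
Reactants: 28 PMB ether
Product: 29 C3 β-alcohol
Conditions: DDQ, CH2Cl2/pH 7 buffer, 0 °C
Reagents that add atoms: none
Why: Oxidative cleavage of the electron-rich PMB ether through a benzylic oxocarbenium ion that water hydrolyses, leaving the isolated alkene and the TBS ether untouched.

Step 20
Reactants: 29 alcohol
Product: 30 C3 ketone
Conditions: Dess–Martin periodinane, NaHCO3, CH2Cl2, 0 °C → rt
Reagents that add atoms: none
Why: Dess–Martin oxidation under buffered, non-enolising conditions, chosen so that C4, now α to a ketone, does not epimerise.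

Step 21
Reactants: 30 ketone
Product: 32 C2=C3 enol triflate, via potassium enolate 31 (not isolated)
Conditions: KN(SiMe3)2, THF, −78 °C; then PhNTf2, −78 → 0 °C
Reagents that add atoms: N-phenylbis(trifluoromethanesulfonimide) O=S(=O)(N(c1ccccc1)S(=O)(=O)C(F)(F)F)C(F)(F)F
Why: Kinetic deprotonation should take the C2 methylene and not the ring-fusion C4 methine, and O-triflation fixes the C2=C3 enol without touching C4.

Step 22
Reactants: 33 methyl propiolate
Product: 34 methyl 2-(tributylstannyl)acrylate
Conditions: Bu3SnH, Pd(PPh3)4 (2 mol%), THF, 0 °C → rt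
Reagents that add atoms: tributyltin hydride CCCC[SnH](CCCC)CCCC
Why: Palladium-catalysed syn hydrostannation of an alkynoate, which places tin on the α-carbon.

Step 23
Reactants: 32 enol triflate; 34 methyl 2-(tributylstannyl)acrylate
Product: 35 methyl 2-(C2=C3-en-3-yl)acrylate (methyl dienoate; C17 OTBS)
Conditions: Pd(PPh3)4 (10 mol%), CuI (20 mol%), LiCl, DMF, 50 °C
Reagents that add atoms: none
Why: Copper-assisted Stille coupling of an enol triflate with an α-stannyl acrylate forms C3–C18 and brings in C19 and C20 at their final oxidation level; the 2-substituted dienoate is used at once to avoid Diels–Alder dimerisation.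

Step 24
Reactants: 35 methyl ester
Product: 36 dienoic acid (C17 OTBS)
Conditions: LiOH, THF/H2O (3:1), rt; then aq. HCl to pH 3
Reagents that add atoms: lithium hydroxide [Li+].[OH-]
Why: Saponification of the unhindered methyl ester, done before the acetate is in place; the silyl ether is stable to hydroxide.

Step 25
Reactants: 36 silyl ether
Product: 37 C17 hydroxy dienoic acid
Conditions: Bu4NF (3 equiv), THF, rt
Reagents that add atoms: none
Why: Fluoride-induced desilylation, driven by the strong Si–F bond, with no effect on the diene acid.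

Step 26
Reactants: 37 hydroxy acid
Product: 39 C17 acetoxy dienoic acid, via mixed anhydride 38 (not isolated)
Conditions: Ac2O, pyridine, DMAP (cat.), CH2Cl2, 0 °C → rt; then aq. NaHCO3/THF; then aq. HCl to pH 3
Reagents that add atoms: acetic anhydride CC(=O)OC(C)=O
Why: Nucleophile-catalysed acetylation of the primary alcohol; the mixed anhydride formed at C19 is hydrolysed back to the acid in the basic aqueous work-up.

Step 27
Reactants: 39 acetoxy dienoic acid
Product: 41 target CNP0404717.1, via bis-epoxy acid 40 (not isolated)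
Conditions: mCPBA (2.4 equiv), CH2Cl2, 0 °C → rt
Reagents that add atoms: 3-chloroperoxybenzoic acid OOC(=O)c1cccc(Cl)c1
Why: Prilezhaev epoxidation of both trisubstituted alkenes, followed by acid-assisted lactonisation of the β,γ-epoxy acid: C2=C3 should be attacked from the β face, because the axial C17H2OAc on the envelope flap C9 covers the α face, and the C19 acid then opens the epoxide at C2 with inversion (C2–O α, C3–OH β, cis-fused five-membered lactone); C12=C13 should be attacked anti to the pseudo-axial C16 methyl of the chair cycloheptene to give the α-epoxide; the C18=C20 acrylate alkene is too electron-poor to react.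

**Compound list**

1 | tert-butyl 2-oxocyclopentane-1-carboxylate | O=C1CCCC1C(=O)OC(C)(C)C | starting material
2 | acrolein | C=CC=O | starting material
3 | tert-butyl (S)-2-oxo-1-(3-oxopropyl)cyclopentane-1-carboxylate | O=C1CCC[C@]1(C(=O)OC(C)(C)C)CCC=O | intermediate
4 | dimethyl (1-diazo-2-oxopropyl)phosphonate | COP(=O)(OC)C(=[N+]=[N-])C(C)=O | starting material
5 | tert-butyl (S)-1-(but-3-yn-1-yl)-2-oxocyclopentane-1-carboxylate | O=C1CCC[C@]1(C(=O)OC(C)(C)C)CCC#C | intermediate
6 | potassium enolate of 5 (C3=C4) | [K+].[O-]C1=CCC[C@]1(C(=O)OC(C)(C)C)CCC#C | intermediate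
7 | tert-butyl (S)-1-(but-3-yn-1-yl)-2-(trifluoromethanesulfonyloxy)cyclopent-2-ene-1-carboxylate | FC(F)(F)S(=O)(=O)OC1=CCC[C@]1(C(=O)OC(C)(C)C)CCC#C | intermediate
8 | (E)-alkenyl(dimethyl)alane from 7 (Al on C14, methyl on C6) | FC(F)(F)S(=O)(=O)OC1=CCC[C@]1(C(=O)OC(C)(C)C)CC/C(C)=C/[Al](C)C | intermediate
9 | tert-butyl (S)-1-[(E)-4-iodo-3-methylbut-3-en-1-yl]-2-(trifluoromethanesulfonyloxy)cyclopent-2-ene-1-carboxylate | FC(F)(F)S(=O)(=O)OC1=CCC[C@]1(C(=O)OC(C)(C)C)CC/C(C)=C/I | intermediate
10 | tributyl(1-ethoxyvinyl)stannane | CCCC[Sn](CCCC)(CCCC)C(=C)OCC | starting material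
11 | tert-butyl (S)-1-[(E)-5-ethoxy-3-methylhexa-3,5-dien-1-yl]-2-(trifluoromethanesulfonyloxy)cyclopent-2-ene-1-carboxylate | FC(F)(F)S(=O)(=O)OC1=CCC[C@]1(C(=O)OC(C)(C)C)CC/C(C)=C/C(=C)OCC | intermediate
12 | tert-butyl (S)-1-[(E)-4-(1-ethoxycyclopropyl)-3-methylbut-3-en-1-yl]-2-(trifluoromethanesulfonyloxy)cyclopent-2-ene-1-carboxylate | FC(F)(F)S(=O)(=O)OC1=CCC[C@]1(C(=O)OC(C)(C)C)CC/C(C)=C/C1(OCC)CC1 | intermediate
13 | (R)-5-[(E)-4-(1-ethoxycyclopropyl)-3-methylbut-3-en-1-yl]-5-(hydroxymethyl)cyclopent-1-en-1-yl trifluoromethanesulfonate | FC(F)(F)S(=O)(=O)OC1=CCC[C@]1(CO)CC/C(C)=C/C1(OCC)CC1 | intermediate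
14 | (S)-3a-[(E)-4-(1-ethoxycyclopropyl)-3-methylbut-3-en-1-yl]-3,3a,4,5-tetrahydro-1H-cyclopenta[c]furan-1-one | O=C1OC[C@]2(CC/C(C)=C/C3(OCC)CC3)CCC=C12 | intermediate
15 | cis-fused γ-lactone (C5(=O)–O–C17) with C3 β-OPMB, C4 β-H and the vinylcyclopropane side chain on C9 | O=C1OC[C@]2(CC/C(C)=C/C3(OCC)CC3)CC[C@@H](OCc3ccc(OC)cc3)[C@H]12 | intermediate
16 | lactol of 15 (C5 hemiacetal, both anomers) | OC1OC[C@]2(CC/C(C)=C/C3(OCC)CC3)CC[C@@H](OCc3ccc(OC)cc3)[C@H]12 | intermediate
17 | alkynol: C4 α-ethynyl, C3 β-OPMB, C9 α-CH2OH, C9 β-[(E)-4-(1-ethoxycyclopropyl)-3-methylbut-3-enyl] cyclopentane | C#C[C@H]1[C@H](OCc2ccc(OC)cc2)CC[C@]1(CO)CC/C(C)=C/C1(OCC)CC1 | intermediate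
18 | enyne precursor: C17 TBS ether of 17 | C#C[C@H]1[C@H](OCc2ccc(OC)cc2)CC[C@]1(CO[Si](C)(C)C(C)(C)C)CC/C(C)=C/C1(OCC)CC1 | intermediate
19 | tricyclic diene: C5=C10, C13=C14 ethyl enol ether, C6 β-methyl, C3 β-OPMB, C17 OTBS | COc1ccc(CO[C@@H]2CC[C@]3(CO[Si](C)(C)C(C)(C)C)CC[C@@]4(C)C=C(OCC)CCC=C4[C@@H]23)cc1 | intermediate
20 | tricyclic C13 ketone with C5=C10 | COc1ccc(CO[C@@H]2CC[C@]3(CO[Si](C)(C)C(C)(C)C)CC[C@@]4(C)CC(=O)CCC=C4[C@@H]23)cc1 | intermediate
21 | tricyclic C13 ketone, C5 α-H (trans B/C) | COc1ccc(CO[C@@H]2CC[C@]3(CO[Si](C)(C)C(C)(C)C)CC[C@@]4(C)CC(=O)CCC[C@@H]4[C@@H]23)cc1 | intermediate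
22 | lithium C12=C13 enolate of 21 | COc1ccc(CO[C@@H]2CC[C@]3(CO[Si](C)(C)C(C)(C)C)CC[C@@]4(C)CC([O-])=CCC[C@@H]4[C@@H]23)cc1.[Li+] | intermediate
23 | 12-(dimethylaminomethyl)-13-ketone (Mannich base, C12 epimers) | COc1ccc(CO[C@@H]2CC[C@]3(CO[Si](C)(C)C(C)(C)C)CC[C@@]4(C)CC(=O)C(CN(C)C)CC[C@@H]4[C@@H]23)cc1 | intermediate
24 | trimethylammonium iodide of 23 | COc1ccc(CO[C@@H]2CC[C@]3(CO[Si](C)(C)C(C)(C)C)CC[C@@]4(C)CC(=O)C(C[N+](C)(C)C)CC[C@@H]4[C@@H]23)cc1.[I-] | intermediate
25 | 12-methylene-13-ketone | COc1ccc(CO[C@@H]2CC[C@]3(CO[Si](C)(C)C(C)(C)C)CC[C@@]4(C)CC(=O)C(=C)CC[C@@H]4[C@@H]23)cc1 | intermediate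
26 | lithium enolate C12(CH3)=C13–O | COc1ccc(CO[C@@H]2CC[C@]3(CO[Si](C)(C)C(C)(C)C)CC[C@@]4(C)CC([O-])=C(C)CC[C@@H]4[C@@H]23)cc1.[Li+] | intermediate
27 | C12(CH3)=C13 enol triflate | COc1ccc(CO[C@@H]2CC[C@]3(CO[Si](C)(C)C(C)(C)C)CC[C@@]4(C)CC(OS(=O)(=O)C(F)(F)F)=C(C)CC[C@@H]4[C@@H]23)cc1 | intermediate
28 | C12=C13 alkene (12-methyl), C3 β-OPMB, C17 OTBS | COc1ccc(CO[C@@H]2CC[C@]3(CO[Si](C)(C)C(C)(C)C)CC[C@@]4(C)CC=C(C)CC[C@@H]4[C@@H]23)cc1 | intermediate
29 | C3 β-alcohol | O[C@@H]1CC[C@]2(CO[Si](C)(C)C(C)(C)C)CC[C@@]3(C)CC=C(C)CC[C@@H]3[C@@H]12 | intermediate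
30 | C3 ketone | O=C1CC[C@]2(CO[Si](C)(C)C(C)(C)C)CC[C@@]3(C)CC=C(C)CC[C@@H]3[C@@H]12 | intermediate
31 | potassium C2=C3 enolate of 30 | [K+].[O-]C1=CC[C@]2(CO[Si](C)(C)C(C)(C)C)CC[C@@]3(C)CC=C(C)CC[C@@H]3[C@@H]12 | intermediate
32 | C2=C3 enol triflate | FC(F)(F)S(=O)(=O)OC1=CC[C@]2(CO[Si](C)(C)C(C)(C)C)CC[C@@]3(C)CC=C(C)CC[C@@H]3[C@@H]12 | intermediate
33 | methyl propiolate | C#CC(=O)OC | starting material
34 | methyl 2-(tributylstannyl)acrylate | C=C(C(=O)OC)[Sn](CCCC)(CCCC)CCCC | intermediate
35 | methyl dienoate: C18(=C20H2)(CO2Me) on C3, C2=C3, C12=C13, C17 OTBS | C=C(C(=O)OC)C1=CC[C@]2(CO[Si](C)(C)C(C)(C)C)CC[C@@]3(C)CC=C(C)CC[C@@H]3[C@@H]12 | intermediate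
36 | dienoic acid, C17 OTBS | C=C(C(=O)O)C1=CC[C@]2(CO[Si](C)(C)C(C)(C)C)CC[C@@]3(C)CC=C(C)CC[C@@H]3[C@@H]12 | intermediate
37 | C17 hydroxy dienoic acid | C=C(C(=O)O)C1=CC[C@]2(CO)CC[C@@]3(C)CC=C(C)CC[C@@H]3[C@@H]12 | intermediate
38 | C19 mixed acetic anhydride of 39 | C=C(C(=O)OC(C)=O)C1=CC[C@]2(COC(C)=O)CC[C@@]3(C)CC=C(C)CC[C@@H]3[C@@H]12 | intermediate
39 | C17 acetoxy dienoic acid | C=C(C(=O)O)C1=CC[C@]2(COC(C)=O)CC[C@@]3(C)CC=C(C)CC[C@@H]3[C@@H]12 | intermediate
40 | bis-epoxy acid (2β,3β-epoxide and 12α,13α-epoxide) | C=C(C(=O)O)[C@@]12O[C@@H]1C[C@]3(COC(C)=O)CC[C@@]4(C)C[C@H]5O[C@@]5(C)CC[C@@H]4[C@@H]23 | intermediate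
41 | CNP0404717.1 | C=C1C(=O)O[C@H]2C[C@]3(COC(C)=O)CC[C@@]4(C)C[C@H]5O[C@@]5(C)CC[C@@H]4[C@H]3[C@@]12O | target

**Step count**

Total: 27 steps. Longest linear sequence: 26 steps (steps 1–21 and 23–27); step 22 prepares stannane 34 in a side branch.

**Steps most likely to fail, with fallbacks**

1. Step 13 (the (5+2) cycloaddition). The trisubstituted vinylcyclopropane alkene may enter the rhodacycle too slowly, so that alkyne oligomerisation or rhodium-induced isomerisation of the vinylcyclopropane to a diene takes over. Fallback: rings B and C are built by an intramolecular Diels–Alder reaction followed by a one-carbon ring expansion, setting out from 11 and coming back at 21. The ethoxydiene 11 is not cyclopropanated but carried through the conditions of steps 7–12, all of which are basic or neutral and are worked up without acid. This gives in turn the diene alcohol F1, the alkylidene lactone F2, the PMB-oxy lactone F3, the lactol F4, the alkynol F5 and the silyl ether dienyne F6. Heating F6 (toluene, 200 °C, sealed tube, radical inhibitor) should join C5–C6 and C10–C12 of the 2-ethoxydiene and the alkyne to give the cyclohexadiene F7, with C6 set by the same chair-like tether as in step 13. Dilute aqueous HCl gives the ketone F8, and Mn(dpm)3/PhSiH3 as in step 15 gives the saturated six-membered ketone F9. Homologation with trimethylsilyldiazomethane and AlMe3 (CH2Cl2, −78 °C, desilylation on work-up) should insert the new methylene between C13 and the less hindered α-carbon, which gives 21.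

2. Step 27 (double epoxidation and lactonisation). The peracid may attack C12=C13 from the wrong face, because the result depends on the cycloheptene conformation. Fallback: the C12–C13 epoxide is made through a bromohydrin, which delivers oxygen to the face opposite to the one an electrophile prefers; it sets out from 39 and comes back at 41. N-Bromosuccinimide in aqueous DME at 0 °C should react first at the isolated, more nucleophilic C12=C13 alkene and give the bromohydrin F12 (bromine on C13, hydroxyl on C12 by anti opening at the tertiary carbon). DBU in MeCN closes it to the epoxy dienoic acid F13. mCPBA (1.2 equiv) then epoxidises only C2=C3, and lactonisation as in step 27 gives 41.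

3. Step 15 (hydrogenation of C5=C10). Hydrogen may be delivered to the β face of C5, which would give the cis B/C fusion. Fallback: hydroxyl-directed hydrogenation, setting out from 20 and coming back at 21. Bu4NF frees the axial α-oriented C17 alcohol to give the hydroxy ketone F10. [Ir(cod)(PCy3)(py)]PF6 under H2 in CH2Cl2 should bind this hydroxyl, which sits 1,3-diaxial to C5, and deliver hydrogen to the α face to give the saturated hydroxy ketone F11. TBSCl and imidazole return 21.

**Further compounds**

F1 | step 13 | (R)-5-[(E)-5-ethoxy-3-methylhexa-3,5-dien-1-yl]-5-(hydroxymethyl)cyclopent-1-en-1-yl trifluoromethanesulfonate | FC(F)(F)S(=O)(=O)OC1=CCC[C@]1(CO)CC/C(C)=C/C(=C)OCC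
F2 | step 13 | (S)-3a-[(E)-5-ethoxy-3-methylhexa-3,5-dien-1-yl]-3,3a,4,5-tetrahydro-1H-cyclopenta[c]furan-1-one | O=C1OC[C@]2(CC/C(C)=C/C(=C)OCC)CCC=C12
F3 | step 13 | ethoxydiene analogue of 15 (cis-fused lactone, C3 β-OPMB) | O=C1OC[C@]2(CC/C(C)=C/C(=C)OCC)CC[C@@H](OCc3ccc(OC)cc3)[C@H]12
F4 | step 13 | ethoxydiene analogue of lactol 16 | OC1OC[C@]2(CC/C(C)=C/C(=C)OCC)CC[C@@H](OCc3ccc(OC)cc3)[C@H]12
F5 | step 13 | ethoxydiene analogue of alkynol 17 | C#C[C@H]1[C@H](OCc2ccc(OC)cc2)CC[C@]1(CO)CC/C(C)=C/C(=C)OCC
F6 | step 13 | ethoxydiene analogue of 18 (dienyne, C17 OTBS) | C#C[C@H]1[C@H](OCc2ccc(OC)cc2)CC[C@]1(CO[Si](C)(C)C(C)(C)C)CC/C(C)=C/C(=C)OCC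
F7 | step 13 | Diels–Alder adduct: six-membered ring C lacking C11, C5=C10, C13=C14 ethyl enol ether, C6 β-methyl | COc1ccc(CO[C@@H]2CC[C@]3(CO[Si](C)(C)C(C)(C)C)CC[C@@]4(C)C=C(OCC)CC=C4[C@@H]23)cc1
F8 | step 13 | six-membered C13 ketone with C5=C10 | COc1ccc(CO[C@@H]2CC[C@]3(CO[Si](C)(C)C(C)(C)C)CC[C@@]4(C)CC(=O)CC=C4[C@@H]23)cc1
F9 | step 13 | saturated six-membered C13 ketone, C5 α-H | COc1ccc(CO[C@@H]2CC[C@]3(CO[Si](C)(C)C(C)(C)C)CC[C@@]4(C)CC(=O)CC[C@@H]4[C@@H]23)cc1
F10 | step 15 | C17 hydroxy ketone with C5=C10 | COc1ccc(CO[C@@H]2CC[C@]3(CO)CC[C@@]4(C)CC(=O)CCC=C4[C@@H]23)cc1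
F11 | step 15 | C17 hydroxy ketone, C5 α-H | COc1ccc(CO[C@@H]2CC[C@]3(CO)CC[C@@]4(C)CC(=O)CCC[C@@H]4[C@@H]23)cc1
F12 | step 27 | bromohydrin of 39 (C13 β-Br, C12 α-OH) | C=C(C(=O)O)C1=CC[C@]2(COC(C)=O)CC[C@@]3(C)C[C@H](Br)[C@@](C)(O)CC[C@@H]3[C@@H]12
F13 | step 27 | 12α,13α-epoxy dienoic acid | C=C(C(=O)O)C1=CC[C@]2(COC(C)=O)CC[C@@]3(C)C[C@H]4O[C@@]4(C)CC[C@@H]3[C@@H]12
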